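4 questions stand on this flask, and they share one answer: where complex with one exchanged peaks, and how wide that peak is.

| flask | starting complex | incoming ligand | remark | time |
|---|---|---|---|---|
| south-west | 0.70 M | 0.95 equiv | run made earlier |  |
| north | 1.1 M | 0.95 equiv | run made earlier |  |
| south-east | 0.50 M | 0.47 equiv | run made earlier |  |
| flask | 0.50 M | 0.950 equiv |  | 30 h |

| run | time / h | complex with one exchanged / % |
|---|---|---|
| south-west | 0.250 | 6.6 |
| south-west | 1.00 | 8.8 |
| south-west | 5.00 | 1.9 |
| south-west | 25.0 | 0.4 |
| north | 0.250 | 8.8 |
| north | 1.00 | 8.8 |
| north | 5.00 | 0.3 |
| north | 25.0 | 0 |
| south-east | 0.250 | 2.8 |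
| south-east | 1.00 | 7.5 |
| south-east | 5.00 | 4.0 |
| south-east | 25.0 | 0.7 |

(scatter of a reading: 1 percentage point)

1. time, not beyond 30 h, at which the flask holds most complex with one exchanged
2. the amount of complex with one exchanged, in percent of the starting complex charged, at that time
3. earliest time at which at least nineteen twentieths of that best amount are there
4. latest time at which they still are



The south-west and north runs have the flask's equivalents. If each step takes two partners, their percentages should fall on one curve of concentration of starting complex times time, a reduced time I call dose. The two runs do keep one order on that scale, so I turn each dose into flask hours by dividing by 0.50 M.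

The lowest rung is the rise: the south-west reading of 6.6% maps to 0.350 h in the flask. The next rung is the top: the north run reads 8.8% at both 0.250 h and 1.00 h, which maps to 0.550 h and 2.20 h. I place the peak between them, so I take the geometric mean of those two doses, 1980 M·s, as the top dose, the dose at the highest point. That puts my peak near 1.10 h, far earlier than the limit of 30 h, at a height read as about 8.8%, give or take 1 percentage point. The last rung is the fall: the south-west reading of 1.9% maps to 7.00 h.

The forecast, “The top is therefore flat”, gives 9.5% at 1.1 h, from 0.7 h to 1.7 h.

The flask gives 9.71% at 0.970 h, and the window asked for runs from 0.664 h to 1.38 h.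

    starting complex + incoming ligand ⇌ leaving ligand + complex with one exchanged (K = 9.60, k = 0.0114 /M/min)
    complex with one exchanged + incoming ligand ⇌ leaving ligand + complex with two exchanged (K = 34.0, k = 0.0295 /M/min)
    complex with two exchanged + incoming ligand ⇌ leaving ligand + complex with three exchanged (K = 0.240, k = 0.0314 /M/min)
    2 starting complex → self-condensation product (k = 0.0261 /M/min)
    leaving ligand + complex with one exchanged → side product (k = 0.0308 /M/min)

Each step here takes two partners. The flask's peak stands at dose 1746 M·s, lower than my top dose of 1980 M·s, and its window lies inside my bracket. Left until 5.0 d, the same flask reaches 109 times the top dose and twice the dose of the last north reading. Its highest amount stays 9.71%, and at its end it holds 0.119% complex with one exchanged.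

(The earlier runs and the new flask stem from a simulated flask from invented constants, and the scatter is random.)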